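**Retrosynthetic overview**
- The C8 2-methylbutanoate is put on last. The 8α,9α-diol comes from dihydroxylation of a C8=C9 cycloheptene anti to the 7β-angelate, and the enone from oxidation of a C1 carbinol followed by isomerisation of an exocyclic C3=C12 alkene.
- Ring C (seven-membered) is closed by ring-closing metathesis after an aldol union of a bicyclic cyclobutanone (fragment A, C11) with the enolate of isopropyl vinyl ketone (fragment B, C6). The C5 oxygen is then removed by radical deoxygenation and C7 is set by catalyst-controlled reduction.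
- Fragment A (cyclobutane and six-membered ring, rings A and B, formed in one step) comes from an intramolecular vinylketene–alkene [2+2] cycloaddition of a trienoic acid derivative. Its absolute configuration is relayed from a C1 carbinol.
- That carbinol is set by a catalytic asymmetric vinylogous Mukaiyama aldol between (E)-3-methylpenta-2,4-dienal and a senecioate-derived silyl dienolate.
- Ring order: A and B together, then C.

Assumption: atoms of bicyclic and tricyclic compounds are cited by longipinane numbering (bridge C1–C2–C3 with C12 on C3; cyclobutane C4, C5, C11, C10; bridge C6–C9; two methyls on C6, one on C10), and the E-enynol, angelic acid and (R)-2-methylbutanoic acid are purchased.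

**Step 1**
Reactants: 1 (E)-3-methylpent-2-en-4-yn-1-ol
Product: 2 (E)-3-methylpenta-2,4-dien-1-ol
Conditions: H2 (1 atm), Pd/CaCO3 poisoned with Pb(OAc)2, quinoline, EtOAc, 0 °C to rt, stopped after 1 equiv H2
Reagents that add atoms: none
Why: Lindlar semihydrogenation reduces only the terminal alkyne and leaves the E-trisubstituted alkene untouched.

**Step 2**
Reactants: 2 (E)-3-methylpenta-2,4-dien-1-ol
Product: 3 (E)-3-methylpenta-2,4-dienal
Conditions: activated MnO2 (10 equiv), CH2Cl2, rt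
Reagents that add atoms: none
Why: Allylic alcohol oxidation with MnO2 stops at the aldehyde and keeps the E geometry.

**Step 3**
Reactants: 4 3-methylbut-2-enoic acid
Product: 5 tert-butyl 3-methylbut-2-enoate
Conditions: t-BuOC(=NH)CCl3 (2 equiv), BF3·OEt2 (cat.), cyclohexane/CH2Cl2, rt
Reagents that add atoms: tert-butyl 2,2,2-trichloroacetimidate, CC(C)(C)OC(=N)C(Cl)(Cl)Cl
Why: Acid-catalysed imidate esterification gives the tert-butyl ester without base, so the double bond does not move out of conjugation.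

**Step 4**
Reactants: 5 tert-butyl 3-methylbut-2-enoate
Product: 7 tert-butyl[(1-tert-butoxy-3-methylbuta-1,3-dien-1-yl)oxy]dimethylsilane, via lithium dienolate 6 (not isolated)
Conditions: LiN(i-Pr)2, THF, −78 °C; then t-BuMe2SiCl, DMPU, −78 °C to rt; distil
Reagents that add atoms: tert-butyldimethylsilyl chloride, CC(C)(C)[Si](C)(C)Cl
Why: Kinetic γ-deprotonation of the enoate and O-silylation (silyl ketene acetal formation) give the vinylogous nucleophile.

**Step 5**
Reactants: 3 (E)-3-methylpenta-2,4-dienal; 7 tert-butyl[(1-tert-butoxy-3-methylbuta-1,3-dien-1-yl)oxy]dimethylsilane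
Product: 8 tert-butyl (2E,5S,6E)-5-hydroxy-3,7-dimethylnona-2,6,8-trienoate
Conditions: SiCl4 (1.1 equiv), (S,S)-binaphthyldiamine-derived bisphosphoramide (5 mol %), i-Pr2NEt (10 mol %), CH2Cl2, −78 °C; aq. NaHCO3 work-up
Reagents that add atoms: none
Why: Lewis-base-activated SiCl4 vinylogous Mukaiyama aldol in which the dienolate reacts only at its γ-carbon and on the Si face of the aldehyde held in the chiral phosphoramide–silicon complex, giving the E-enoate and the 5S carbinol (the later C1); the catalyst enantiomer is chosen from the usual Re-face preference of the (R,R)-catalyst and the sense is checked by Mosher analysis.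

**Step 6**
Reactants: 8 tert-butyl (2E,5S,6E)-5-hydroxy-3,7-dimethylnona-2,6,8-trienoate
Product: 9 tert-butyldimethylsilyl (2E,5S,6E)-5-[(tert-butyldimethylsilyl)oxy]-3,7-dimethylnona-2,6,8-trienoate
Conditions: t-BuMe2SiOTf (3 equiv), 2,6-lutidine, CH2Cl2, 0 °C to rt; used after filtration through a short pad
Reagents that add atoms: tert-butyldimethylsilyl trifluoromethanesulfonate, CC(C)(C)[Si](C)(C)OS(=O)(=O)C(F)(F)F
Why: The silyl triflate silylates the carbinol and, by the same Lewis-acid tert-butyl cleavage known for tert-butyl carbamates, exchanges the tert-butyl ester for the silyl ester with loss of isobutene.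

**Step 7**
Reactants: 9 tert-butyldimethylsilyl (2E,5S,6E)-5-[(tert-butyldimethylsilyl)oxy]-3,7-dimethylnona-2,6,8-trienoate
Product: 12 (1R,2S,5R,7R)-2-[(tert-butyldimethylsilyl)oxy]-7-ethenyl-7-methyl-4-methylidenebicyclo[3.1.1]heptan-6-one, via acid chloride 10 (not isolated), via vinylketene 11 (not isolated)
Conditions: (COCl)2, DMF (cat.), CH2Cl2, 0 °C to rt; concentrate; slow addition (8 h) to Et3N (3 equiv), toluene, reflux, 0.005 M
Reagents that add atoms: none
Why: Neutral conversion of the silyl ester to the acid chloride and vinylogous dehydrochlorination give a vinylketene that undergoes intramolecular ketene–alkene [2+2] cycloaddition; the carbonyl carbon (the later C5) bonds to C11 so that charge builds at the tertiary allylic C10 (bridged mode), the addition is suprafacial on the E-alkene (10-methyl syn to the C1–C3 bridge, 10-vinyl anti), and the alkene face is fixed by minimised 1,3-allylic strain at the silyloxy carbon, which sets C4, C10 and C11 (all R) with the 1-silyloxy group trans to C10.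

**Step 8**
Reactants: 13 2-methylpropanal
Product: 14 4-methylpent-1-en-3-ol (racemic)
Conditions: CH2=CHMgBr, THF, 0 °C; dilute aq. HCl
Reagents that add atoms: vinylmagnesium bromide, C=C[Mg]Br
Why: Grignard 1,2-addition to the aldehyde.

**Step 9**
Reactants: 14 4-methylpent-1-en-3-ol
Product: 15 4-methylpent-1-en-3-one
Conditions: Dess–Martin periodinane, CH2Cl2, 0 °C to rt; distil
Reagents that add atoms: none
Why: Dess–Martin oxidation of the secondary allylic alcohol gives the vinyl ketone under non-acidic conditions.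

**Step 10**
Reactants: 15 4-methylpent-1-en-3-one
Product: 16 trimethyl[(4-methylpenta-1,3-dien-3-yl)oxy]silane
Conditions: Me3SiOTf, Et3N, Et2O, 0 °C; distil
Reagents that add atoms: trimethylsilyl trifluoromethanesulfonate, C[Si](C)(C)OS(=O)(=O)C(F)(F)F
Why: Soft enolisation at the only α-hydrogen gives the regiodefined silyl dienol ether and avoids exposing the vinyl ketone to an amide base.

**Step 11**
Reactants: 12 (1R,2S,5R,7R)-2-[(tert-butyldimethylsilyl)oxy]-7-ethenyl-7-methyl-4-methylidenebicyclo[3.1.1]heptan-6-one; 16 trimethyl[(4-methylpenta-1,3-dien-3-yl)oxy]silane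
Product: 20 O-[(1R,2S,5R,6R,7R)-2-[(tert-butyldimethylsilyl)oxy]-7-ethenyl-7-methyl-4-methylidene-6-(2-methyl-3-oxopent-4-en-2-yl)bicyclo[3.1.1]heptan-6-yl] S-methyl carbonodithioate, via lithium enolate 17 (not isolated), via lithium aldolate 18 (not isolated), via lithium xanthate 19 (not isolated)
Conditions: 16, MeLi, THF, 0 °C to rt; then 12, −78 °C; then CS2, DMPU, −78 to −20 °C; then MeI, 0 °C
Reagents that add atoms: carbon disulfide, S=C=S; iodomethane, CI
Why: Silyl–lithium exchange gives the regiodefined enolate, whose aldol addition to the strained, non-enolisable cyclobutanone takes the face remote from the C1–C3 bridge (that bridge is pushed over the other face by the syn 10-methyl), so the new chain is anti like the 10-vinyl group and the oxygen syn (5R); the tertiary aldolate is trapped in the same flask as the S-methyl xanthate, which cannot undergo Chugaev elimination because its only β-hydrogens are at bridgeheads.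

**Step 12**
Reactants: 20 O-[(1R,2S,5R,6R,7R)-2-[(tert-butyldimethylsilyl)oxy]-7-ethenyl-7-methyl-4-methylidene-6-(2-methyl-3-oxopent-4-en-2-yl)bicyclo[3.1.1]heptan-6-yl] S-methyl carbonodithioate
Product: 21 O-[(1S,4R,5R,10R,11R)-1-[(tert-butyldimethylsilyl)oxy]-7-oxolongipina-3(12),8-dien-5-yl] S-methyl carbonodithioate
Conditions: second-generation Hoveyda–Grubbs catalyst RuCl2(H2IMes)(=CH-C6H4-2-O-i-Pr) (10 mol %), toluene, 80 °C, 0.005 M
Reagents that add atoms: none
Why: Ring-closing metathesis between the vinyl ketone and the 10-vinyl group, held close together in a 1,3-diaxial relation on the cyclobutane, closes ring C as the cis-enone with loss of ethene.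

**Step 13**
Reactants: 21 O-[(1S,4R,5R,10R,11R)-1-[(tert-butyldimethylsilyl)oxy]-7-oxolongipina-3(12),8-dien-5-yl] S-methyl carbonodithioate
Product: 22 (1S,4R,5S,10R,11R)-1-[(tert-butyldimethylsilyl)oxy]longipina-3(12),8-dien-7-one
Conditions: Bu3SnH (2 equiv, syringe pump), AIBN (0.2 equiv), toluene, 90 °C
Reagents that add atoms: none
Why: Barton–McCombie deoxygenation, in which the tertiary C5 radical is locked by ring C and can take hydrogen only on the face opposite the C6–C9 bridge, so the 5S hydrogen is set by the ring system.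

**Step 14**
Reactants: 22 (1S,4R,5S,10R,11R)-1-[(tert-butyldimethylsilyl)oxy]longipina-3(12),8-dien-7-one
Product: 23 (1S,4R,5S,7R,10R,11R)-1-[(tert-butyldimethylsilyl)oxy]longipina-3(12),8-dien-7-ol (7β-OH)
Conditions: (S)-2-methyl-CBS-oxazaborolidine (0.3 equiv), catecholborane (2 equiv), toluene, −78 to −40 °C
Reagents that add atoms: none
Why: Corey–Bakshi–Shibata reduction in which the quaternary C6 is taken as the large and the vinylic C8 as the small group, so the (S)-catalyst gives the 7R allylic alcohol by 1,2-reduction; the locally symmetric bridge offers no opposing substrate bias.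

**Step 15**
Reactants: 24 angelic acid, (2Z)-2-methylbut-2-enoic acid
Product: 25 (2Z)-2-methylbut-2-enoic 2,4,6-trichlorobenzoic anhydride
Conditions: 2,4,6-Cl3C6H2COCl (1.0 equiv), Et3N (1.1 equiv), toluene, 0 °C to rt; filter under argon and use the toluene solution directly
Reagents that add atoms: 2,4,6-trichlorobenzoyl chloride, O=C(Cl)c1c(Cl)cc(Cl)cc1Cl
Why: Yamaguchi mixed-anhydride formation, in which the carboxylate displaces chloride from the aroyl chloride; no nucleophilic catalyst is present, so the Z alkene does not isomerise.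

**Step 16**
Reactants: 23 (1S,4R,5S,7R,10R,11R)-1-[(tert-butyldimethylsilyl)oxy]longipina-3(12),8-dien-7-ol; 25 (2Z)-2-methylbut-2-enoic 2,4,6-trichlorobenzoic anhydride
Product: 27 (1S,4R,5S,7R,10R,11R)-1-[(tert-butyldimethylsilyl)oxy]longipina-3(12),8-dien-7-yl (2Z)-2-methylbut-2-enoate, via lithium alkoxide 26 (not isolated)
Conditions: LiN(SiMe3)2 (1.1 equiv), THF, −78 °C; then 25 (1.5 equiv, toluene solution), −78 to 0 °C; cold dilute aq. HCl
Reagents that add atoms: none
Why: The preformed lithium alkoxide of the hindered neopentylic alcohol attacks the mixed anhydride only at the angeloyl carbonyl, because the aroyl carbonyl is shielded by its two ortho chlorines; this low-temperature acyl transfer needs none of the nucleophilic catalysts that turn angelates into tiglates.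

**Step 17**
Reactants: 27 (1S,4R,5S,7R,10R,11R)-1-[(tert-butyldimethylsilyl)oxy]longipina-3(12),8-dien-7-yl (2Z)-2-methylbut-2-enoate
Product: 28 (1S,4R,5S,7R,10R,11R)-1-hydroxylongipina-3(12),8-dien-7-yl (2Z)-2-methylbut-2-enoate
Conditions: HF·pyridine, pyridine, THF, 0 °C to rt
Reagents that add atoms: none
Why: Fluoride desilylation frees the C1 carbinol without touching the angelate or the alkenes.

**Step 18**
Reactants: 28 (1S,4R,5S,7R,10R,11R)-1-hydroxylongipina-3(12),8-dien-7-yl (2Z)-2-methylbut-2-enoate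
Product: 30 (4R,5S,7R,10R,11R)-1-oxolongipina-2,8-dien-7-yl (2Z)-2-methylbut-2-enoate, via deconjugated ketone 29 (not isolated)
Conditions: Dess–Martin periodinane, CH2Cl2, rt; then Et3N (3 equiv), rt
Reagents that add atoms: none
Why: Dess–Martin oxidation gives the β,γ-unsaturated ketone, which the amine isomerises to the conjugated verbenone-type enone; both neighbouring bridgeheads forbid any other enolisation.

**Step 19**
Reactants: 30 (4R,5S,7R,10R,11R)-1-oxolongipina-2,8-dien-7-yl (2Z)-2-methylbut-2-enoate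
Product: 31 (4R,5S,7S,8S,9S,10R,11R)-8,9-dihydroxy-1-oxolongipin-2-en-7-yl (2Z)-2-methylbut-2-enoate
Conditions: OsO4 (5 mol %), N-methylmorpholine N-oxide (1.5 equiv), acetone/H2O 5:1, 0 °C to rt
Reagents that add atoms: osmium tetroxide, O=[Os](=O)(=O)=O; N-methylmorpholine N-oxide, C[N+]1([O-])CCOCC1; water, O
Why: Upjohn dihydroxylation attacks the isolated cis-disubstituted C8=C9 in preference to the two conjugated trisubstituted alkenes, and on the face anti to the allylic 7β-acyloxy group (Kishi's empirical rule), giving the 8α,9α-cis-diol.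

**Step 20**
Reactants: 32 (R)-2-methylbutanoic acid
Product: 33 (R)-2-methylbutanoyl chloride
Conditions: (COCl)2 (0.95 equiv), DMF (cat.), CH2Cl2, 0 °C to rt; purge with argon and use the solution directly
Reagents that add atoms: oxalyl chloride, O=C(Cl)C(=O)Cl
Why: Vilsmeier-type chlorination of the acid runs without base, so no ketene forms and the α-stereocentre is untouched.

**Step 21**
Reactants: 31 (4R,5S,7S,8S,9S,10R,11R)-8,9-dihydroxy-1-oxolongipin-2-en-7-yl (2Z)-2-methylbut-2-enoate; 33 (R)-2-methylbutanoyl chloride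
Product: 34 (4R,5S,7S,8S,9S,10R,11R)-9-hydroxy-8-{[(2R)-2-methylbutanoyl]oxy}-1-oxolongipin-2-en-7-yl (2Z)-2-methylbut-2-enoate (target)
Conditions: 33 (1.1 equiv), pyridine (3 equiv), DMAP (0.1 equiv), CH2Cl2, −40 to −10 °C
Reagents that add atoms: none
Why: DMAP-catalysed acylation by the acid chloride takes the less hindered C8 hydroxyl, because the C9 hydroxyl is neopentylic next to quaternary C10; pyridine is too weak a base to form the ketene, so the α-stereocentre stays R, and the low temperature suppresses acyl migration and double acylation.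

**Compound list**
1 | (E)-3-methylpent-2-en-4-yn-1-ol | C#C/C(C)=C/CO | starting material
2 | (E)-3-methylpenta-2,4-dien-1-ol | C=C/C(C)=C/CO | intermediate
3 | (E)-3-methylpenta-2,4-dienal | C=C/C(C)=C/C=O | intermediate
4 | 3-methylbut-2-enoic acid | CC(C)=CC(=O)O | starting material
5 | tert-butyl 3-methylbut-2-enoate | CC(C)=CC(=O)OC(C)(C)C | intermediate
6 | lithium 1-tert-butoxy-3-methylbuta-1,3-dien-1-olate (not isolated) | [Li+].[O-]C(OC(C)(C)C)=CC(C)=C | intermediate
7 | tert-butyl[(1-tert-butoxy-3-methylbuta-1,3-dien-1-yl)oxy]dimethylsilane (ketene acetal geometry not controlled, inconsequential) | CC(C)(C)OC(O[Si](C)(C)C(C)(C)C)=CC(C)=C | intermediate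
8 | tert-butyl (2E,5S,6E)-5-hydroxy-3,7-dimethylnona-2,6,8-trienoate | C=C/C(C)=C/[C@@H](O)C/C(C)=C/C(=O)OC(C)(C)C | intermediate
9 | tert-butyldimethylsilyl (2E,5S,6E)-5-[(tert-butyldimethylsilyl)oxy]-3,7-dimethylnona-2,6,8-trienoate | C=C/C(C)=C/[C@@H](O[Si](C)(C)C(C)(C)C)C/C(C)=C/C(=O)O[Si](C)(C)C(C)(C)C | intermediate
10 | (2E,5S,6E)-5-[(tert-butyldimethylsilyl)oxy]-3,7-dimethylnona-2,6,8-trienoyl chloride (not isolated) | C=C/C(C)=C/[C@@H](O[Si](C)(C)C(C)(C)C)C/C(C)=C/C(=O)Cl | intermediate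
11 | (5S,6E)-5-[(tert-butyldimethylsilyl)oxy]-7-methyl-3-methylidenenona-1,6,8-trien-1-one, the vinylketene (not isolated) | C=C/C(C)=C/[C@@H](O[Si](C)(C)C(C)(C)C)CC(=C)C=C=O | intermediate
12 | (1R,2S,5R,7R)-2-[(tert-butyldimethylsilyl)oxy]-7-ethenyl-7-methyl-4-methylidenebicyclo[3.1.1]heptan-6-one | C=C[C@@]2(C)[C@@H]3[C@@H](O[Si](C)(C)C(C)(C)C)CC(=C)[C@H]2C3=O | intermediate
13 | 2-methylpropanal | CC(C)C=O | starting material
14 | 4-methylpent-1-en-3-ol (racemic) | CC(C)C(O)C=C | intermediate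
15 | 4-methylpent-1-en-3-one | CC(C)C(=O)C=C | intermediate
16 | trimethyl[(4-methylpenta-1,3-dien-3-yl)oxy]silane | CC(C)=C(O[Si](C)(C)C)C=C | intermediate
17 | lithium 4-methylpenta-1,3-dien-3-olate (not isolated) | [Li+].[O-]C(C=C)=C(C)C | intermediate
18 | lithium aldolate of 12 and 17, 5-O-lithio, chain anti to the C1–C3 bridge (not isolated) | C=C[C@@]2(C)[C@@H]3[C@@H](O[Si](C)(C)C(C)(C)C)CC(=C)[C@H]2[C@]3([O-])C(C)(C)C(=O)C=C.[Li+] | intermediate
19 | lithium O-alkyl carbonodithioate of 18 (not isolated) | C=C[C@@]2(C)[C@@H]3[C@@H](O[Si](C)(C)C(C)(C)C)CC(=C)[C@H]2[C@]3(OC(=S)[S-])C(C)(C)C(=O)C=C.[Li+] | intermediate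
20 | O-[(1R,2S,5R,6R,7R)-2-[(tert-butyldimethylsilyl)oxy]-7-ethenyl-7-methyl-4-methylidene-6-(2-methyl-3-oxopent-4-en-2-yl)bicyclo[3.1.1]heptan-6-yl] S-methyl carbonodithioate | C=C[C@@]2(C)[C@@H]3[C@@H](O[Si](C)(C)C(C)(C)C)CC(=C)[C@H]2[C@]3(OC(=S)SC)C(C)(C)C(=O)C=C | intermediate
21 | O-[(1S,4R,5R,10R,11R)-1-[(tert-butyldimethylsilyl)oxy]-7-oxolongipina-3(12),8-dien-5-yl] S-methyl carbonodithioate | O=C1C=C[C@@]2(C)[C@@H]3[C@@H](O[Si](C)(C)C(C)(C)C)CC(=C)[C@H]2[C@]3(OC(=S)SC)C1(C)C | intermediate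
22 | (1S,4R,5S,10R,11R)-1-[(tert-butyldimethylsilyl)oxy]longipina-3(12),8-dien-7-one | O=C1C=C[C@@]2(C)[C@@H]3[C@@H](O[Si](C)(C)C(C)(C)C)CC(=C)[C@H]2[C@@H]3C1(C)C | intermediate
23 | (1S,4R,5S,7R,10R,11R)-1-[(tert-butyldimethylsilyl)oxy]longipina-3(12),8-dien-7-ol | O[C@@H]1C=C[C@@]2(C)[C@@H]3[C@@H](O[Si](C)(C)C(C)(C)C)CC(=C)[C@H]2[C@@H]3C1(C)C | intermediate
24 | angelic acid, (2Z)-2-methylbut-2-enoic acid | C/C=C(/C)C(=O)O | starting material
25 | (2Z)-2-methylbut-2-enoic 2,4,6-trichlorobenzoic anhydride | C/C=C(/C)C(=O)OC(=O)c1c(Cl)cc(Cl)cc1Cl | intermediate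
26 | lithium alkoxide of 23 (not isolated) | [Li+].[O-][C@@H]1C=C[C@@]2(C)[C@@H]3[C@@H](O[Si](C)(C)C(C)(C)C)CC(=C)[C@H]2[C@@H]3C1(C)C | intermediate
27 | (1S,4R,5S,7R,10R,11R)-1-[(tert-butyldimethylsilyl)oxy]longipina-3(12),8-dien-7-yl (2Z)-2-methylbut-2-enoate | C/C=C(/C)C(=O)O[C@@H]1C=C[C@@]2(C)[C@@H]3[C@@H](O[Si](C)(C)C(C)(C)C)CC(=C)[C@H]2[C@@H]3C1(C)C | intermediate
28 | (1S,4R,5S,7R,10R,11R)-1-hydroxylongipina-3(12),8-dien-7-yl (2Z)-2-methylbut-2-enoate | C/C=C(/C)C(=O)O[C@@H]1C=C[C@@]2(C)[C@@H]3[C@@H](O)CC(=C)[C@H]2[C@@H]3C1(C)C | intermediate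
29 | (4R,5S,7R,10R,11R)-1-oxolongipina-3(12),8-dien-7-yl (2Z)-2-methylbut-2-enoate (not isolated) | C/C=C(/C)C(=O)O[C@@H]1C=C[C@@]2(C)[C@@H]3C(=O)CC(=C)[C@H]2[C@@H]3C1(C)C | intermediate
30 | (4R,5S,7R,10R,11R)-1-oxolongipina-2,8-dien-7-yl (2Z)-2-methylbut-2-enoate | C/C=C(/C)C(=O)O[C@@H]1C=C[C@@]2(C)[C@@H]3C(=O)C=C(C)[C@H]2[C@@H]3C1(C)C | intermediate
31 | (4R,5S,7S,8S,9S,10R,11R)-8,9-dihydroxy-1-oxolongipin-2-en-7-yl (2Z)-2-methylbut-2-enoate | C/C=C(/C)C(=O)O[C@@H]1[C@@H](O)[C@@H](O)[C@@]2(C)[C@@H]3C(=O)C=C(C)[C@H]2[C@@H]3C1(C)C | intermediate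
32 | (R)-2-methylbutanoic acid | CC[C@@H](C)C(=O)O | starting material
33 | (R)-2-methylbutanoyl chloride | CC[C@@H](C)C(=O)Cl | intermediate
34 | (4R,5S,7S,8S,9S,10R,11R)-9-hydroxy-8-{[(2R)-2-methylbutanoyl]oxy}-1-oxolongipin-2-en-7-yl (2Z)-2-methylbut-2-enoate | C/C=C(/C)C(=O)O[C@@H]1[C@@H](OC(=O)[C@H](C)CC)[C@@H](O)[C@@]2(C)[C@@H]3C(=O)C=C(C)[C@H]2[C@@H]3C1(C)C | target

**Step count**
Total step count: 21.
Longest linear sequence: 14 steps (steps 1, 2, 5, 6, 7, 11, 12, 13, 14, 16, 17, 18, 19, 21; the branch through steps 3 and 4 is equally long).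

**Three steps most likely to fail, with fallbacks**

Step 7 (vinylogous ketene generation and [2+2]). The γ-deprotonation of the enoyl chloride may be unselective, or the vinylketene may dimerise before it cyclises. The fallback sets out from silyl ester 9. Mild hydrolysis (K2CO3, MeOH/H2O, 0 °C) gives (2E,5S,6E)-5-[(tert-butyldimethylsilyl)oxy]-3,7-dimethylnona-2,6,8-trienoic acid F1. Its dianion (2.2 equiv LiN(i-Pr)2, THF, −78 to 0 °C) is protonated at the α-carbon on inverse quench into cold aqueous acid, which gives the deconjugated (5S,6E)-5-[(tert-butyldimethylsilyl)oxy]-7-methyl-3-methylidenenona-6,8-dienoic acid F2. Activation of F2 with 2-chloro-1-methylpyridinium iodide and Et3N in toluene at 80 °C under slow addition then forms vinylketene 11 by an ordinary α-elimination, and its cycloaddition comes back to the route at ketone 12.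

Step 11 (aldol union and in-flask xanthate formation). The vinyl ketone enolate may add poorly to the hindered cyclobutanone, or the tertiary aldolate may not be captured. The fallback sets out from ketone 12 and builds the chain stepwise. Lithiated 2-methylpropanenitrile (LiN(i-Pr)2, THF, −78 °C) adds on the same face and gives 2-[(1R,2S,5R,6R,7R)-2-[(tert-butyldimethylsilyl)oxy]-7-ethenyl-6-hydroxy-7-methyl-4-methylidenebicyclo[3.1.1]heptan-6-yl]-2-methylpropanenitrile F3. Reduction with i-Bu2AlH (toluene, −78 °C, aqueous tartrate work-up) gives 2-[(1R,2S,5R,6R,7R)-2-[(tert-butyldimethylsilyl)oxy]-7-ethenyl-6-hydroxy-7-methyl-4-methylidenebicyclo[3.1.1]heptan-6-yl]-2-methylpropanal F4. Addition of CH2=CHMgBr gives 4-[(1R,2S,5R,6R,7R)-2-[(tert-butyldimethylsilyl)oxy]-7-ethenyl-6-hydroxy-7-methyl-4-methylidenebicyclo[3.1.1]heptan-6-yl]-4-methylpent-1-en-3-ol F5 as both C3 epimers. MnO2 oxidises only the allylic carbinol and gives the free aldol 4-[(1R,2S,5R,6R,7R)-2-[(tert-butyldimethylsilyl)oxy]-7-ethenyl-6-hydroxy-7-methyl-4-methylidenebicyclo[3.1.1]heptan-6-yl]-4-methylpent-1-en-3-one F6. Ring-closing metathesis with the same RuCl2(H2IMes)(=CH-C6H4-2-O-i-Pr) catalyst gives (1S,4R,5R,10R,11R)-1-[(tert-butyldimethylsilyl)oxy]-5-hydroxylongipina-3(12),8-dien-7-one F7. Methyl chlorooxoacetate and DMAP give methyl (1S,4R,5R,10R,11R)-1-[(tert-butyldimethylsilyl)oxy]-7-oxolongipina-3(12),8-dien-5-yl oxalate F8. Bu3SnH/AIBN reduction of F8 comes back to the route at enone 22.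

Step 14 (catalyst-controlled reduction at C7). The oxazaborolidine may not distinguish the quaternary from the vinylic side of the ketone. The fallback sets out from enone 22. Unselective 1,2-reduction (NaBH4, CeCl3·7H2O, MeOH, −40 °C) gives 23 together with its C7 epimer (1S,4R,5S,7S,10R,11R)-1-[(tert-butyldimethylsilyl)oxy]longipina-3(12),8-dien-7-ol F9. The two diastereomers are separated by chromatography. F9 is oxidised back to 22 with MnO2 and recycled, and the route is rejoined at alcohol 23.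

**Further compounds**
F1 | step 7 | (2E,5S,6E)-5-[(tert-butyldimethylsilyl)oxy]-3,7-dimethylnona-2,6,8-trienoic acid | C=C/C(C)=C/[C@@H](O[Si](C)(C)C(C)(C)C)C/C(C)=C/C(=O)O
F2 | step 7 | (5S,6E)-5-[(tert-butyldimethylsilyl)oxy]-7-methyl-3-methylidenenona-6,8-dienoic acid | C=C/C(C)=C/[C@@H](O[Si](C)(C)C(C)(C)C)CC(=C)CC(=O)O
F3 | step 11 | 2-[(1R,2S,5R,6R,7R)-2-[(tert-butyldimethylsilyl)oxy]-7-ethenyl-6-hydroxy-7-methyl-4-methylidenebicyclo[3.1.1]heptan-6-yl]-2-methylpropanenitrile | C=C[C@@]2(C)[C@@H]3[C@@H](O[Si](C)(C)C(C)(C)C)CC(=C)[C@H]2[C@]3(O)C(C)(C)C#N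
F4 | step 11 | 2-[(1R,2S,5R,6R,7R)-2-[(tert-butyldimethylsilyl)oxy]-7-ethenyl-6-hydroxy-7-methyl-4-methylidenebicyclo[3.1.1]heptan-6-yl]-2-methylpropanal | C=C[C@@]2(C)[C@@H]3[C@@H](O[Si](C)(C)C(C)(C)C)CC(=C)[C@H]2[C@]3(O)C(C)(C)C=O
F5 | step 11 | 4-[(1R,2S,5R,6R,7R)-2-[(tert-butyldimethylsilyl)oxy]-7-ethenyl-6-hydroxy-7-methyl-4-methylidenebicyclo[3.1.1]heptan-6-yl]-4-methylpent-1-en-3-ol (C3 epimers) | C=C[C@@]2(C)[C@@H]3[C@@H](O[Si](C)(C)C(C)(C)C)CC(=C)[C@H]2[C@]3(O)C(C)(C)C(O)C=C
F6 | step 11 | 4-[(1R,2S,5R,6R,7R)-2-[(tert-butyldimethylsilyl)oxy]-7-ethenyl-6-hydroxy-7-methyl-4-methylidenebicyclo[3.1.1]heptan-6-yl]-4-methylpent-1-en-3-one | C=C[C@@]2(C)[C@@H]3[C@@H](O[Si](C)(C)C(C)(C)C)CC(=C)[C@H]2[C@]3(O)C(C)(C)C(=O)C=C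
F7 | step 11 | (1S,4R,5R,10R,11R)-1-[(tert-butyldimethylsilyl)oxy]-5-hydroxylongipina-3(12),8-dien-7-one | O=C1C=C[C@@]2(C)[C@@H]3[C@@H](O[Si](C)(C)C(C)(C)C)CC(=C)[C@H]2[C@]3(O)C1(C)C
F8 | step 11 | methyl (1S,4R,5R,10R,11R)-1-[(tert-butyldimethylsilyl)oxy]-7-oxolongipina-3(12),8-dien-5-yl oxalate | O=C1C=C[C@@]2(C)[C@@H]3[C@@H](O[Si](C)(C)C(C)(C)C)CC(=C)[C@H]2[C@]3(OC(=O)C(=O)OC)C1(C)C
F9 | step 14 | (1S,4R,5S,7S,10R,11R)-1-[(tert-butyldimethylsilyl)oxy]longipina-3(12),8-dien-7-ol | O[C@H]1C=C[C@@]2(C)[C@@H]3[C@@H](O[Si](C)(C)C(C)(C)C)CC(=C)[C@H]2[C@@H]3C1(C)C
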